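## Analysis of the target

The target consists of two trans-3,4-dibenzyl-γ-butyrolactones (each ring O1, C2=O, C3, C4, C5), each with a 3,4-dimethoxybenzyl group on C4 and a guaiacyl-type benzyl group on C3, so each half has the arctigenin skeleton in its (3S,4S) form. The halves are joined by one diaryl ether: the phenolic oxygen on C4 of the guaiacyl ring of the first half (ring A) is bonded to C5 of the corresponding ring of the second half (ring B, numbered from its benzylic carbon C1), which keeps OMe on C3 and a free OH on C4. All four stereocentres are S and trans within each lactone; the two lactones are too far apart to influence each other, so the homochiral relation can only come from using one enantiopure building block twice. The lactones are sensitive to hydroxide and alkoxide and can epimerise at C3 through their enolates, and the free, electron-rich phenol is sensitive to oxidants. The hard part is the ether bond at C5 of ring B, a carbon ortho to a free hydroxyl in a 1,2,3-trioxygenated arene, which joins two fragments that are otherwise almost the same. Oxidative phenol coupling would not separate C–O from C–C coupling, and a copper-mediated etherification would need an electron-rich aryl halide with an alkoxy group in the ortho position. The strategy rests on the adjacent oxygens of ring B (OMe on C3, OH on C4, OAr on C5): an aryne across C4–C5, flanked by the C3 methoxy group, can take the aryloxide at C5 and a boron hydroxyl surrogate at C4 in one event, with the methoxy group directing the regiochemistry.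

## Retrosynthetic reasoning

**23 back to 22.** The C4–OH of ring B is replaced by a C4–B(pin) group. The ortho-oxygenated phenol is the most oxidation-prone part of the molecule, so it is unmasked last. The forward step must oxidise one C–B bond without opening either lactone.

**22 back to 11 and 20, through aryne 21.** Two bonds on neighbouring carbons of ring B are cut: the diaryl ether bond C5–O and the C4–B bond. This is the only place where the molecule divides into two halves of equal size that share all their stereochemistry. Cutting here also removes the need for a protected ortho-halophenol and a hindered Ullmann coupling. Borate 11 carries both the nucleophilic oxygen and the electrophilic boron; silyl triflate 20 is the latent aryne. The forward reaction must add oxygen at C5, not C4, and must capture the C4 carbanion at boron before it finds a proton.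

**11 back to 9 and 10, then to 8, then to 4 and 6.** The O–B bond is cut to phenol 9 and pinacolborane 10. Phenol 9 comes from its benzyl ether 8. In 8 the C3–CH2Ar bond is cut, giving lactone 4 (as its lithium enolate 7) and benzylic bromide 6, which comes from alcohol 5. Alkylation of a β-substituted butyrolactone enolate is the standard way to set the trans C3/C4 relation, because the C4 substituent blocks one face.

**20 back to 4 and 18.** The same C3–CH2Ar bond is cut, here through the sodium enolate 19 of lactone 4. The sodium enolate is reactive enough to be alkylated at low temperature without a polar co-solvent, which suits an electrophile that also carries a triflate. The silyl and triflate groups are placed on the benzylic bromide before it meets the lactone, because their installation requires an organolithium reagent that a lactone would not survive.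

**18 back to 17, 14, 13 and 12.** Bromide 18 comes from alcohol 17. The ortho-silyl triflate of 17 is traced through triflate silyl ether 16 and phenoxide 15 to the bis-silyl ether 14 of bromophenol 13: bromine–lithium exchange followed by O-to-C silyl migration places silicon on the carbon that bore bromine. Diol 13 is the reduction product of 12, in which bromine already sits ortho to the hydroxyl and meta to the methoxy group, as the aryne precursor requires.

**4 back to 3, 2 and 1.** The C3–C4 bond of lactone 4 is cut to diazoacetate 3; a chiral dirhodium carbenoid inserts into one of the two enantiotopic C–H bonds of the central methylene of the propyl chain. This sets the only stereocentre that is not substrate-controlled, and it serves both halves. Diazoacetate 3 comes from alcohol 1 through bromoacetate 2.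

## Alternatives that were turned down

**Alternative 1: silicon-tethered radical cyclisation for both OCH2 carbons.**
- Disconnection: the C4–C5 bonds of both lactones. Each ring OCH2 carbon is brought in as a silicon-bound CH2 radical, tethered through oxygen to a benzylic carbinol next to the future C4.
- Key step: Bu3SnH with a radical initiator converts two bromomethylsilyl ethers on a diaryl ether bis-enoate into α-silyl radicals. These close 5-exo-trig onto the enoate β-carbons and give the bis(oxasilacyclopentane) diester A1. Tamao oxidation, lactonisation and hydrogenolysis of both benzylic C–O bonds and of the phenol benzyl ether would follow.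
- For: the diaryl ether is made early on simple arenes by established chemistry. The radical conditions are neutral. 5-exo closure through a temporary silicon-containing ring is dependable.
- Against: two carbinol stereocentres must be made enantioselectively and are then destroyed. C3 is set by hydrogen transfer to an acyclic ester-stabilised radical with no clear facial bias, so it would have to be corrected later by equilibration. Every stereochemical leak is doubled by the two-fold event. Stoichiometric tin and several operations per arm after the cyclisation make the route clearly longer.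
- Comparison: for the ether bond it is stronger, since no untested step is involved. The chosen route offers instead no sacrificial stereocentres, stereocontrol by one catalytic step plus substrate-controlled alkylation, and a union of two finished halves.

**Alternative 2: two-directional dithiane addition and core benzylation on a chiral butenolide.**
- Disconnection: in both lactones at once, the bond from C4 to its benzylic carbon (as an acyl anion equivalent) and the C3–CH2Ar bond.
- Key step: two equivalents of a lithiated aryl dithiane add 1,4 to a menthol-derived alkoxybutenolide. The two resulting enolates are trapped by the two benzylic bromide ends of a preformed diaryl ether core, giving A2 with all four ring stereocentres. Desulfurisation with Raney Ni, conversion of the acetal carbons into ring CH2 groups and benzyl ether removal would follow.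
- For: all reaction types are established for single lignan lactones. The auxiliary controls both new centres of each ring. If the double alkylation works, the step count is the lowest of all options.
- Against: the unsymmetrical diaryl ether bis-electrophile must be made first, with the problems of a hindered ortho-oxygenated ether only moved to an earlier stage. Each molecule of core must be alkylated by two separate enolates, so half-reacted material is the expected main by-product. Two dithianes, two acetals and a stoichiometric auxiliary must be removed afterwards.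
- Comparison: it is stronger in precedent and possibly shorter. The chosen strategy offers a late union in which both partners are made by routine chemistry and the ether oxygen and the hydroxyl position are fixed in the same step, with no sulfur or auxiliary removal.

**Alternative 3: desymmetrising Baeyer–Villiger expansion of a cyclobutanone.**
- Disconnection: the O1–C5 bond of the monomeric lactone.
- Key step: a chiral catalyst and a peroxide make one of the two enantiotopic CH2 groups of the prochiral cyclobutanone A4 migrate to oxygen. A4 would be reached from a commercial allylarene by ketene cycloaddition and dechlorination. The product A3 is the same compound as lactone 4.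
- For: no diazo compound and no rhodium, a cheap oxidant, and about the same number of steps to the lactone.
- Against: it addresses only the monomer and says nothing about the ether and hydroxyl array, which is the real problem of this target. The element that distinguishes the migrating groups is a remote benzyl substituent on a nearly flat four-membered ring, so enantiocontrol depends heavily on the catalyst.
- Comparison: for safe handling and cost of the lactone it is as strong or stronger, and it could replace steps 1 to 3 without changing the rest. The chosen strategy supplies the plan for joining the halves that this one lacks.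

Key step: step 13

Remark: the S configuration of lactone 4 from Rh2(4S-MPPIM)4 is assigned by analogy with related 3-arylpropyl diazoacetates. If the R lactone should form, the mirror-image catalyst Rh2(4R-MPPIM)4 is used and nothing else changes. Alcohol 5 is taken as a commercial chemical.

## Route

Step 1
Reactants: 1 3-(3,4-dimethoxyphenyl)propan-1-ol
Product: 2 3-(3,4-dimethoxyphenyl)propyl bromoacetate
Conditions: BrCH2COBr, NaHCO3, MeCN, 0 °C to rt
Reagents that add atoms: bromoacetyl bromide, O=C(Br)CBr
Why: O-acylation of a primary alcohol by an acid bromide; the hydrogen carbonate removes HBr so the electron-rich arene is not touched.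

Step 2
Reactants: 2 3-(3,4-dimethoxyphenyl)propyl bromoacetate
Product: 3 3-(3,4-dimethoxyphenyl)propyl diazoacetate
Conditions: TsNHNHTs, DBU, THF, 0 °C
Reagents that add atoms: N,N'-ditosylhydrazine, Cc1ccc(cc1)S(=O)(=O)NNS(=O)(=O)c1ccc(C)cc1
Why: N-alkylation of the bis-sulfonyl hydrazine by the bromoacetate, then base-induced loss of two sulfinate groups, gives the diazo ester (diazo transfer from a sulfonyl hydrazine under mild conditions).

Step 3
Reactants: 3 3-(3,4-dimethoxyphenyl)propyl diazoacetate
Product: 4 (S)-4-(3,4-dimethoxybenzyl)dihydrofuran-2(3H)-one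
Conditions: Rh2(4S-MPPIM)4 (1 mol%), CH2Cl2, reflux, slow addition of 3
Reagents that add atoms: none
Why: intramolecular carbenoid C–H insertion catalysed by a chiral dirhodium carboxamidate; the five-membered transition state directs the carbene to the central methylene of the chain, and the ligand set chooses between its two enantiotopic hydrogens, which sets C4 as S. The carboxamidate ligands make the carbene less electrophilic and so disfavour addition to the dimethoxyphenyl ring.

Step 4
Reactants: 5 4-(benzyloxy)-3-methoxybenzyl alcohol
Product: 6 4-(benzyloxy)-3-methoxybenzyl bromide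
Conditions: PBr3, Et2O, 0 °C
Reagents that add atoms: phosphorus tribromide, BrP(Br)Br
Why: conversion of a benzylic alcohol into the bromide through its phosphite ester; the labile electron-rich bromide is used without storage.

Step 5
Reactants: 4 (S)-4-(3,4-dimethoxybenzyl)dihydrofuran-2(3H)-one; 6 4-(benzyloxy)-3-methoxybenzyl bromide
Product: 8 (3S,4S)-3-[4-(benzyloxy)-3-methoxybenzyl]-4-(3,4-dimethoxybenzyl)dihydrofuran-2(3H)-one, via lactone lithium enolate 7 (not isolated)
Conditions: LiN(SiMe3)2, THF, −78 °C; then 6, DMPU, −78 to −30 °C
Reagents that add atoms: none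
Why: alkylation of a lactone enolate with a benzylic bromide; the bromide approaches the enolate face opposite the C4 benzyl group, so the new C3 centre forms trans to C4 and is S.

Step 6
Reactants: 8 (3S,4S)-3-[4-(benzyloxy)-3-methoxybenzyl]-4-(3,4-dimethoxybenzyl)dihydrofuran-2(3H)-one
Product: 9 (3S,4S)-4-(3,4-dimethoxybenzyl)-3-(4-hydroxy-3-methoxybenzyl)dihydrofuran-2(3H)-one
Conditions: H2 (1 atm), Pd/C, EtOAc/EtOH, rt
Reagents that add atoms: none
Why: hydrogenolysis of the benzyl aryl ether; the lactone, the methyl ethers and the benzylic C–C bonds are inert under these conditions.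

Step 7
Reactants: 9 (3S,4S)-4-(3,4-dimethoxybenzyl)-3-(4-hydroxy-3-methoxybenzyl)dihydrofuran-2(3H)-one; 10 pinacolborane
Product: 11 2-[4-{[(3S,4S)-4-(3,4-dimethoxybenzyl)-2-oxotetrahydrofuran-3-yl]methyl}-2-methoxyphenoxy]-4,4,5,5-tetramethyl-1,3,2-dioxaborolane
Conditions: HBpin (1.1 equiv), Et3N (cat.), toluene, rt to 50 °C; evaporation under argon
Reagents that add atoms: none
Why: dehydrogenative O-borylation of a phenol (alcoholysis of the B–H bond with loss of H2); without a catalyst pinacolborane does not reduce the lactone. The moisture-sensitive borate is used at once.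

Step 8
Reactants: 12 5-bromovanillin
Product: 13 2-bromo-4-(hydroxymethyl)-6-methoxyphenol
Conditions: NaBH4, MeOH/THF, 0 °C; aq. NH4Cl
Reagents that add atoms: none
Why: hydride reduction of the aldehyde; the aryl bromide and the phenol are unaffected.

Step 9
Reactants: 13 2-bromo-4-(hydroxymethyl)-6-methoxyphenol
Product: 14 {2-bromo-6-methoxy-4-[(trimethylsilyloxy)methyl]phenoxy}trimethylsilane
Conditions: (Me3Si)2NH, Me3SiCl (cat.), THF, 60 °C; evaporation
Reagents that add atoms: hexamethyldisilazane, C[Si](C)(C)N[Si](C)(C)C
Why: silylation of both hydroxyl groups with ammonia as the only by-product, so the water-sensitive bis-silyl ether needs no aqueous work-up.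

Step 10
Reactants: 14 {2-bromo-6-methoxy-4-[(trimethylsilyloxy)methyl]phenoxy}trimethylsilane
Product: 17 4-(hydroxymethyl)-2-methoxy-6-(trimethylsilyl)phenyl trifluoromethanesulfonate, via lithium phenoxide 15 (not isolated), via triflate silyl ether 16 (not isolated)
Conditions: n-BuLi, THF, −100 to −80 °C; Tf2O, −100 to −80 °C; then 1 M HCl, THF, 0 °C, short
Reagents that add atoms: trifluoromethanesulfonic anhydride, O=S(=O)(OS(=O)(=O)C(F)(F)F)C(F)(F)F
Why: bromine–lithium exchange, then retro-Brook 1,3-shift of silicon from the phenolic oxygen to the lithiated carbon, then O-triflation of the phenoxide. Dilute acid cleaves only the alkyl silyl ether; the aryl–silicon bond has no ortho or para donor and lies next to the deactivating triflate, so it is not protodesilylated.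

Step 11
Reactants: 17 4-(hydroxymethyl)-2-methoxy-6-(trimethylsilyl)phenyl trifluoromethanesulfonate
Product: 18 4-(bromomethyl)-2-methoxy-6-(trimethylsilyl)phenyl trifluoromethanesulfonate
Conditions: CBr4, PPh3, CH2Cl2, 0 °C
Reagents that add atoms: tetrabromomethane, BrC(Br)(Br)Br
Why: Appel reaction; the neutral conditions leave the aryl silane and the triflate intact.

Step 12
Reactants: 4 (S)-4-(3,4-dimethoxybenzyl)dihydrofuran-2(3H)-one; 18 4-(bromomethyl)-2-methoxy-6-(trimethylsilyl)phenyl trifluoromethanesulfonate
Product: 20 4-{[(3S,4S)-4-(3,4-dimethoxybenzyl)-2-oxotetrahydrofuran-3-yl]methyl}-2-methoxy-6-(trimethylsilyl)phenyl trifluoromethanesulfonate, via lactone sodium enolate 19 (not isolated)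
Conditions: NaN(SiMe3)2 (1.0 equiv), THF, −78 °C; then 18, THF, −78 °C; AcOH quench at −78 °C
Reagents that add atoms: none
Why: trans-selective alkylation of the sodium enolate of 4 by the benzylic bromide (attack anti to the C4 benzyl group, C3 becomes S). The sodium enolate is nucleophilic enough to react at −78 °C without a polar co-solvent or warming, so the mixture can be quenched cold before the enolate finds the triflate sulfur. The base is used up by 4 before 18 is added, and the triflate has no ortho hydrogen, so base cannot trigger aryne formation; the latent aryne needs fluoride.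

Step 13
Reactants: 11 2-[4-{[(3S,4S)-4-(3,4-dimethoxybenzyl)-2-oxotetrahydrofuran-3-yl]methyl}-2-methoxyphenoxy]-4,4,5,5-tetramethyl-1,3,2-dioxaborolane; 20 4-{[(3S,4S)-4-(3,4-dimethoxybenzyl)-2-oxotetrahydrofuran-3-yl]methyl}-2-methoxy-6-(trimethylsilyl)phenyl trifluoromethanesulfonate
Product: 22 2-[2-(4-{[(3S,4S)-4-(3,4-dimethoxybenzyl)-2-oxotetrahydrofuran-3-yl]methyl}-2-methoxyphenoxy)-4-{[(3S,4S)-4-(3,4-dimethoxybenzyl)-2-oxotetrahydrofuran-3-yl]methyl}-6-methoxyphenyl]-4,4,5,5-tetramethyl-1,3,2-dioxaborolane, via 3-methoxyaryne 21 (not isolated)
Conditions: CsF (2 equiv), 18-crown-6 (cat.), 4 Å MS, THF, rt to 40 °C; 20 added slowly to 11 (1.5 equiv)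
Reagents that add atoms: none
Why: Proposed new method: fluoride attacks the trimethylsilyl group of 20 and triflate leaves from the neighbouring carbon, giving aryne 21 with its triple bond across C4–C5 of ring B; fluoride (or aryloxide already set free) also adds to the boron of 11 and turns the neutral borate into an ate complex that releases its aryloxide. The aryloxide adds to C5, the aryne carbon remote from the methoxy group, because the inductively withdrawing C3–OMe distorts the aryne so that C5 is the more linear and more electrophilic carbon and the negative charge develops at C4 next to oxygen. The C4 aryl anion is then captured by a neutral boron centre, either the fluoro pinacol borate left behind by the aryloxide or a second molecule of 11 (which releases a new aryloxide and makes the process a chain), forming the C4–B bond; the net result is insertion of the aryne into the O–B bond of 11. The closest known reaction types are fluoride-triggered aryne insertions into heteroatom–silicon and heteroatom–tin σ-bonds, three-component couplings of arynes with phenoxides and an electrophile, and the O-arylation of free phenols by silyl aryl triflates, in which the same carbanion is protonated. No ring closes and no stereocentre forms, and the four existing centres are untouched as long as no lactone enolate is produced. The step needs regioselectivity (C5 over C4), which the methoxy group beside the triple bond provides, and chemoselectivity (boron capture over proton transfer). For the latter, the flask contains no O–H or N–H acid and no acidic solvent, 11 is in excess and mostly neutral because CsF dissolves only slowly, the lactone α-hydrogen of the same molecule sits para to C4 and cannot reach it, and the anion is stabilised by two ortho oxygens, which should make it long-lived enough to find boron. Slow addition of 20 keeps the aryne concentration low and limits aryne self-reaction.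

Step 14
Reactants: 22 2-[2-(4-{[(3S,4S)-4-(3,4-dimethoxybenzyl)-2-oxotetrahydrofuran-3-yl]methyl}-2-methoxyphenoxy)-4-{[(3S,4S)-4-(3,4-dimethoxybenzyl)-2-oxotetrahydrofuran-3-yl]methyl}-6-methoxyphenyl]-4,4,5,5-tetramethyl-1,3,2-dioxaborolane
Product: 23 (3S,4S)-4-(3,4-dimethoxybenzyl)-3-[4-(5-{[(3S,4S)-4-(3,4-dimethoxybenzyl)-2-oxotetrahydrofuran-3-yl]methyl}-2-hydroxy-3-methoxyphenoxy)-3-methoxybenzyl]dihydrofuran-2(3H)-one
Conditions: 30% H2O2, pH 7 phosphate buffer, THF, 0 °C
Reagents that add atoms: hydrogen peroxide, OO
Why: oxidation of an aryl boronate: hydroperoxide adds to boron, the electron-rich aryl group shifts from boron to oxygen, and the borate ester hydrolyses to the phenol. The neutral buffer protects both lactones and limits protodeboronation of the di-ortho-oxygenated boronate, which is oxidised directly after step 13.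

## Compound list

1 | 3-(3,4-dimethoxyphenyl)propan-1-ol | COc1ccc(CCCO)cc1OC | starting material
2 | 3-(3,4-dimethoxyphenyl)propyl bromoacetate | COc1ccc(CCCOC(=O)CBr)cc1OC | intermediate
3 | 3-(3,4-dimethoxyphenyl)propyl diazoacetate | COc1ccc(CCCOC(=O)C=[N+]=[N-])cc1OC | intermediate
4 | (S)-4-(3,4-dimethoxybenzyl)dihydrofuran-2(3H)-one | COc1ccc(C[C@@H]2COC(=O)C2)cc1OC | intermediate
5 | 4-(benzyloxy)-3-methoxybenzyl alcohol | COc1cc(CO)ccc1OCc1ccccc1 | starting material
6 | 4-(benzyloxy)-3-methoxybenzyl bromide | COc1cc(CBr)ccc1OCc1ccccc1 | intermediate
7 | lithium (S)-4-(3,4-dimethoxybenzyl)-4,5-dihydrofuran-2-olate (lithium enolate of 4) | COc1ccc(C[C@@H]2COC([O-])=C2)cc1OC.[Li+] | intermediate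
8 | (3S,4S)-3-[4-(benzyloxy)-3-methoxybenzyl]-4-(3,4-dimethoxybenzyl)dihydrofuran-2(3H)-one | COc1ccc(C[C@@H]2COC(=O)[C@H]2Cc2ccc(OCc3ccccc3)c(OC)c2)cc1OC | intermediate
9 | (3S,4S)-4-(3,4-dimethoxybenzyl)-3-(4-hydroxy-3-methoxybenzyl)dihydrofuran-2(3H)-one | COc1ccc(C[C@@H]2COC(=O)[C@H]2Cc2ccc(O)c(OC)c2)cc1OC | intermediate
10 | pinacolborane (4,4,5,5-tetramethyl-1,3,2-dioxaborolane) | CC1(C)OBOC1(C)C | starting material
11 | 2-[4-{[(3S,4S)-4-(3,4-dimethoxybenzyl)-2-oxotetrahydrofuran-3-yl]methyl}-2-methoxyphenoxy]-4,4,5,5-tetramethyl-1,3,2-dioxaborolane | COc1ccc(C[C@@H]2COC(=O)[C@H]2Cc2ccc(OB3OC(C)(C)C(C)(C)O3)c(OC)c2)cc1OC | intermediate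
12 | 5-bromovanillin (3-bromo-4-hydroxy-5-methoxybenzaldehyde) | COc1cc(C=O)cc(Br)c1O | starting material
13 | 2-bromo-4-(hydroxymethyl)-6-methoxyphenol | COc1cc(CO)cc(Br)c1O | intermediate
14 | {2-bromo-6-methoxy-4-[(trimethylsilyloxy)methyl]phenoxy}trimethylsilane | COc1cc(CO[Si](C)(C)C)cc(Br)c1O[Si](C)(C)C | intermediate
15 | lithium 2-methoxy-6-(trimethylsilyl)-4-[(trimethylsilyloxy)methyl]phenolate | COc1cc(CO[Si](C)(C)C)cc([Si](C)(C)C)c1[O-].[Li+] | intermediate
16 | 2-methoxy-6-(trimethylsilyl)-4-[(trimethylsilyloxy)methyl]phenyl trifluoromethanesulfonate | COc1cc(CO[Si](C)(C)C)cc([Si](C)(C)C)c1OS(=O)(=O)C(F)(F)F | intermediate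
17 | 4-(hydroxymethyl)-2-methoxy-6-(trimethylsilyl)phenyl trifluoromethanesulfonate | COc1cc(CO)cc([Si](C)(C)C)c1OS(=O)(=O)C(F)(F)F | intermediate
18 | 4-(bromomethyl)-2-methoxy-6-(trimethylsilyl)phenyl trifluoromethanesulfonate | COc1cc(CBr)cc([Si](C)(C)C)c1OS(=O)(=O)C(F)(F)F | intermediate
19 | sodium (S)-4-(3,4-dimethoxybenzyl)-4,5-dihydrofuran-2-olate (sodium enolate of 4) | COc1ccc(C[C@@H]2COC([O-])=C2)cc1OC.[Na+] | intermediate
20 | 4-{[(3S,4S)-4-(3,4-dimethoxybenzyl)-2-oxotetrahydrofuran-3-yl]methyl}-2-methoxy-6-(trimethylsilyl)phenyl trifluoromethanesulfonate | COc1cc(C[C@@H]2C(=O)OC[C@H]2Cc2ccc(OC)c(OC)c2)cc([Si](C)(C)C)c1OS(=O)(=O)C(F)(F)F | intermediate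
21 | (3S,4S)-3-[(3-methoxy-4,5-didehydrophenyl)methyl]-4-(3,4-dimethoxybenzyl)dihydrofuran-2(3H)-one (3-methoxyaryne) | COC1=CC(C[C@@H]2C(=O)OC[C@H]2Cc2ccc(OC)c(OC)c2)=CC#C1 | intermediate
22 | 2-[2-(4-{[(3S,4S)-4-(3,4-dimethoxybenzyl)-2-oxotetrahydrofuran-3-yl]methyl}-2-methoxyphenoxy)-4-{[(3S,4S)-4-(3,4-dimethoxybenzyl)-2-oxotetrahydrofuran-3-yl]methyl}-6-methoxyphenyl]-4,4,5,5-tetramethyl-1,3,2-dioxaborolane | COc1ccc(C[C@@H]2COC(=O)[C@H]2Cc2ccc(Oc3cc(C[C@@H]4C(=O)OC[C@H]4Cc4ccc(OC)c(OC)c4)cc(OC)c3B3OC(C)(C)C(C)(C)O3)c(OC)c2)cc1OC | intermediate
23 | (3S,4S)-4-(3,4-dimethoxybenzyl)-3-[4-(5-{[(3S,4S)-4-(3,4-dimethoxybenzyl)-2-oxotetrahydrofuran-3-yl]methyl}-2-hydroxy-3-methoxyphenoxy)-3-methoxybenzyl]dihydrofuran-2(3H)-one (CNP0183104.1) | COc1ccc(C[C@@H]2COC(=O)[C@H]2Cc2ccc(Oc3cc(C[C@@H]4C(=O)OC[C@H]4Cc4ccc(OC)c(OC)c4)cc(OC)c3O)c(OC)c2)cc1OC | target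

## Step count and least certain steps

Total step count: 14. Longest linear sequence: 8 steps (1 to 23 through steps 1, 2, 3, 5, 6, 7, 13 and 14). The branch from 12 has 7 steps (8 to 14).

**Step 13 (key step).**
- Most likely failure: proton transfer to the C4 aryl anion, from a lactone α-position of another molecule or from traces of water, outruns capture at boron. The ether then forms without the boron group, and the lactone enolates that arise can epimerise or be arylated. A second risk is that boron binds fluoride so firmly that aryne release stalls.
- Fallback by known chemistry, setting out from 12, 4 and 9 and rejoining the route at 23: 12 is O-benzylated (BnBr, K2CO3, DMF) to 4-(benzyloxy)-3-bromo-5-methoxybenzaldehyde F1. This is reduced (NaBH4) to [4-(benzyloxy)-3-bromo-5-methoxyphenyl]methanol F2 and brominated (PBr3) to 2-(benzyloxy)-1-bromo-5-(bromomethyl)-3-methoxybenzene F3. Alkylation of 4 under the conditions of step 5, through its lithium enolate 7, gives (3S,4S)-3-[4-(benzyloxy)-3-bromo-5-methoxybenzyl]-4-(3,4-dimethoxybenzyl)dihydrofuran-2(3H)-one F4. Ullmann ether coupling of F4 with phenol 9 (CuI, picolinic acid, K3PO4, DMSO, 90 °C) gives the C4 O-benzyl ether of the target F5, and hydrogenolysis (H2, Pd/C) gives 23. The C4 oxygen is then present from the start and the ether bond is made by copper catalysis, at the cost of a slow coupling at a hindered, electron-rich bromide.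

**Step 14.**
- Most likely failure: protodeboronation of the di-ortho-oxygenated aryl boronate by ipso-protonation in the aqueous medium before the oxidant has reacted, or lactone opening if the pH rises.
- Fallback, from 22 back to 23: crude 22 is treated with KHF2 in aqueous methanol to give the potassium aryltrifluoroborate F6, a more robust boron species. F6 is oxidised within minutes by KHSO5 (as Oxone) in acetone/water at rt to give 23.

**Step 12.**
- Most likely failure: attack of the sodium enolate or of residual amide base on the triflate sulfur, with loss of the triflyl group, or proton exchange between the product and unreacted enolate, which leaves alkylation incomplete and gives some double alkylation.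
- Fallback, from 15 and 4 back to 20, introducing the triflate last: phenoxide 15 is O-benzylated in the flask (BnBr, DMF co-solvent, rt). After an acidic work-up that removes the benzylic silyl group, [4-(benzyloxy)-3-methoxy-5-(trimethylsilyl)phenyl]methanol F7 is isolated. Appel bromination gives [2-(benzyloxy)-5-(bromomethyl)-3-methoxyphenyl]trimethylsilane F8. Alkylation of 4 under the conditions of step 5, through its lithium enolate 7, gives (3S,4S)-3-[4-(benzyloxy)-3-methoxy-5-(trimethylsilyl)benzyl]-4-(3,4-dimethoxybenzyl)dihydrofuran-2(3H)-one F9. Hydrogenolysis (H2, Pd/C) gives (3S,4S)-4-(3,4-dimethoxybenzyl)-3-[4-hydroxy-3-methoxy-5-(trimethylsilyl)benzyl]dihydrofuran-2(3H)-one F10, and triflation (Tf2O, pyridine, CH2Cl2, 0 °C) gives 20.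

**Step 3.**
- Most likely failure: insufficient or reversed enantioselection, or diversion of the carbenoid into addition to the electron-rich dimethoxyphenyl ring, insertion at the benzylic position, or carbene dimerisation.
- Fallback by auxiliary control, from 1 back to 4: 1 is oxidised (TEMPO, NaOCl, NaClO2) to 3-(3,4-dimethoxyphenyl)propanoic acid F11. F11 is coupled through its pivaloyl mixed anhydride with lithiated (R)-4-benzyloxazolidin-2-one to give (R)-4-benzyl-3-[3-(3,4-dimethoxyphenyl)propanoyl]oxazolidin-2-one F12. The sodium Z-enolate (NaN(SiMe3)2, THF, −78 °C) is alkylated with tert-butyl bromoacetate on the face away from the auxiliary benzyl group, giving tert-butyl (3S)-4-[(4R)-4-benzyl-2-oxooxazolidin-3-yl]-3-(3,4-dimethoxybenzyl)-4-oxobutanoate F13. Reductive removal of the auxiliary (LiBH4, THF, 0 °C) gives tert-butyl (3S)-4-(3,4-dimethoxyphenyl)-3-(hydroxymethyl)butanoate F14, and acid (CF3CO2H, CH2Cl2) closes the lactone to 4.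

## Further compounds

F1 | step 13 | 4-(benzyloxy)-3-bromo-5-methoxybenzaldehyde | COc1cc(C=O)cc(Br)c1OCc1ccccc1
F2 | step 13 | [4-(benzyloxy)-3-bromo-5-methoxyphenyl]methanol | COc1cc(CO)cc(Br)c1OCc1ccccc1
F3 | step 13 | 2-(benzyloxy)-1-bromo-5-(bromomethyl)-3-methoxybenzene | COc1cc(CBr)cc(Br)c1OCc1ccccc1
F4 | step 13 | (3S,4S)-3-[4-(benzyloxy)-3-bromo-5-methoxybenzyl]-4-(3,4-dimethoxybenzyl)dihydrofuran-2(3H)-one | COc1cc(C[C@@H]2C(=O)OC[C@H]2Cc2ccc(OC)c(OC)c2)cc(Br)c1OCc1ccccc1
F5 | step 13 | O-benzyl ether of 23 at the C4 hydroxyl of ring B | COc1ccc(C[C@@H]2COC(=O)[C@H]2Cc2ccc(Oc3cc(C[C@@H]4C(=O)OC[C@H]4Cc4ccc(OC)c(OC)c4)cc(OC)c3OCc3ccccc3)c(OC)c2)cc1OC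
F6 | step 14 | potassium aryltrifluoroborate corresponding to 22 | COc1ccc(C[C@@H]2COC(=O)[C@H]2Cc2ccc(Oc3cc(C[C@@H]4C(=O)OC[C@H]4Cc4ccc(OC)c(OC)c4)cc(OC)c3[B-](F)(F)F)c(OC)c2)cc1OC.[K+]
F7 | step 12 | [4-(benzyloxy)-3-methoxy-5-(trimethylsilyl)phenyl]methanol | COc1cc(CO)cc([Si](C)(C)C)c1OCc1ccccc1
F8 | step 12 | [2-(benzyloxy)-5-(bromomethyl)-3-methoxyphenyl]trimethylsilane | COc1cc(CBr)cc([Si](C)(C)C)c1OCc1ccccc1
F9 | step 12 | (3S,4S)-3-[4-(benzyloxy)-3-methoxy-5-(trimethylsilyl)benzyl]-4-(3,4-dimethoxybenzyl)dihydrofuran-2(3H)-one | COc1cc(C[C@@H]2C(=O)OC[C@H]2Cc2ccc(OC)c(OC)c2)cc([Si](C)(C)C)c1OCc1ccccc1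
F10 | step 12 | (3S,4S)-4-(3,4-dimethoxybenzyl)-3-[4-hydroxy-3-methoxy-5-(trimethylsilyl)benzyl]dihydrofuran-2(3H)-one | COc1cc(C[C@@H]2C(=O)OC[C@H]2Cc2ccc(OC)c(OC)c2)cc([Si](C)(C)C)c1O
F11 | step 3 | 3-(3,4-dimethoxyphenyl)propanoic acid | COc1ccc(CCC(=O)O)cc1OC
F12 | step 3 | (R)-4-benzyl-3-[3-(3,4-dimethoxyphenyl)propanoyl]oxazolidin-2-one | COc1ccc(CCC(=O)N2[C@H](Cc3ccccc3)COC2=O)cc1OC
F13 | step 3 | tert-butyl (3S)-4-[(4R)-4-benzyl-2-oxooxazolidin-3-yl]-3-(3,4-dimethoxybenzyl)-4-oxobutanoate | COc1ccc(C[C@@H](CC(=O)OC(C)(C)C)C(=O)N2[C@H](Cc3ccccc3)COC2=O)cc1OC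
F14 | step 3 | tert-butyl (3S)-4-(3,4-dimethoxyphenyl)-3-(hydroxymethyl)butanoate | COc1ccc(C[C@@H](CC(=O)OC(C)(C)C)CO)cc1OC
A1 | alternative 1 | bis(oxasilacyclopentane) diester from the two-fold silicon-tethered radical cyclisation | C[Si]1(C)C[C@H]([C@H](Cc2ccc(Oc3cc(C[C@@H]([C@H]4C[Si](C)(C)O[C@@H]4c5ccc(OC)c(OC)c5)C(=O)OC)cc(OC)c3OCc3ccccc3)c(OC)c2)C(=O)OC)[C@@H](c2ccc(OC)c(OC)c2)O1
A2 | alternative 2 | bis(dithianyl) bis(menthyloxy lactone) from the two-directional addition and alkylation | COc1ccc(C3(SCCCS3)[C@@H]2[C@@H](O[C@H]3C[C@@H](C)CC[C@@H]3C(C)C)OC(=O)[C@H]2Cc2ccc(Oc3cc(C[C@@H]4C(=O)O[C@H](O[C@H]5C[C@@H](C)CC[C@@H]5C(C)C)[C@H]4C5(SCCCS5)c4ccc(OC)c(OC)c4)cc(OC)c3OCc3ccccc3)c(OC)c2)cc1OC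
A3 | alternative 3 | (S)-4-(3,4-dimethoxybenzyl)dihydrofuran-2(3H)-one (identical with 4) | COc1ccc(C[C@@H]2COC(=O)C2)cc1OC
A4 | alternative 3 | 3-(3,4-dimethoxybenzyl)cyclobutan-1-one | COc1ccc(CC2CC(=O)C2)cc1OC
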